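I decided to judge this flask by one number, the rate at which starting material disappears once the feed has ended, and to read it from Tuesday's run.

| flask | starting material | second substrate | free catalyst | remark | time |
|---|---|---|---|---|---|
| Tuesday's | 0.050 M (fed, over 20 min) | 1 equiv | 0.74 mol% | run made earlier; the fed solution adds 1.0 times the starting volume |  |
| flask | 0.050 M (fed, over 20 min) | 1.00 equiv | 0.37 mol% | the fed solution adds 1.0 times the starting volume | 10 h |

Tuesday's run (percent of the starting material charged)

| time / min | starting material / % | target / % |
|---|---|---|
| 10.0 | 39.4 | 7.2 |
| 15.0 | 57.7 | 19.0 |
| 20.0 | 70.6 | 30.0 |
| 30.0 | 47.4 | 51.0 |
| 50.0 | 21.6 | 77.0 |
| 80.0 | 7.1 | 94.4 |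
| 120 | 0.6 | 98.1 |

(each reading ± 1 percentage point)

- charges are per starting volume, the dose included; the dosed solution carries all of it
- what may be going on: starting material + free catalyst <-> catalyst intermediate A; catalyst intermediate A -> free catalyst + target; second substrate + free catalyst <-> catalyst intermediate B; catalyst intermediate B -> free catalyst + second product
- the reaction counts as stopped when no species that holds the starting material changes by six tenths of a point or more over the second half of the time
- percentages count the whole charge, also what has not yet gone in
- no earlier run changes the charge of free catalyst; that part of a forecast is a guess

- at 10 h, what has stopped the reaction, if anything has (forward and back rates have come level / no working catalyst is left / all of the starting material has reacted / it is still moving)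
- share of the starting material used up at 10 h
- target at 10 h, in percent of the starting material charged

In Tuesday's run the starting material fell from 47.4% at 30.0 min to 7.1% at 80.0 min, which reads as a pseudo-first-order constant of 0.0380 min⁻¹. This flask has half of Tuesday's catalyst, so I scaled in proportion, which is a guess, and got 0.0190 min⁻¹. That is the tail constant, the share of the standing starting material that reacts per minute.

Next I needed what stands at the end of the feed, assuming the same constant holds during dosing. I took the amount as climbing roughly linearly, so I used the midpoint between nothing and its final value as its average. Starting from the full charge, the first round left 81.0%. Putting that back in, the second round left 84.6%. From there the tail gave 0.416% at half time and 0.00140% at 10 h.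

The weak link was the half-time amount: the stopping rule in the notes above looks at the change over the second half of the time. So I reread the constant from the later Tuesday readings, 50.0 min to 80.0 min, which gave 0.0371 min⁻¹. Scaled the same way, it left 0.470% at half time. I committed to a reaction finished by consumption of the starting material.

The forecast gave all of the starting material has reacted, with 99.9% conversion and 99.3% target, and it conceded: “The linear catalyst scaling is a guess.”

The flask gave all of the starting material has reacted, with >99.9% conversion and >99.9% target. At the end of the feed it held 84.1% starting material. Carried forward from there at 0.0190 min⁻¹, that becomes 0.413% at 5.00 h, and the flask held 0.266%.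

    starting material + free catalyst ⇌ catalyst intermediate A (K = 16.0 M⁻¹, k = 310 M⁻¹ min⁻¹)
    catalyst intermediate A → free catalyst + target (k = 65.0 min⁻¹)
    second substrate + free catalyst ⇌ catalyst intermediate B (K = 29.0 M⁻¹, k = 560 M⁻¹ min⁻¹)
    catalyst intermediate B → free catalyst + second product (k = 12.0 min⁻¹)

For the neighbour flask, with the same charges read at 2.5 h, the tail constant gives 7.17% starting material left. The computed neighbour flask has 7.0% of the charge still there, unbound, and 93.0% target.

(All runs stem from a simulated flask with constants of no real substance, noise included.)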